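## Retrosynthetic overview

1. Target 18 is cut at the O2' ester (acid 15) and at an O1' silyl ether, back to diol 14, whose C3'–OH arises by hydrolysis of the oxirane in 13.
2. The strategy rests on the three contiguous oxygen-bearing chain carbons on coumarin C6: benzylic C1', acyloxy-bearing C2' and gem-dimethyl C3'. They are read as an aryl ketone at C1' next to a C2'=C3' alkene, so C1'–H is cut back to epoxy ketone 11, and the C2'–O and C3'–O bonds of 11 to enone 10 (catalytic asymmetric nucleophilic epoxidation).
3. Enone 10 is the Meyer–Schuster isomer of aryl alkynol 8, which comes from Sonogashira coupling of 6-iodo-7-methoxycoumarin 6 with alkynol 7.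
4. Ring order: the benzene ring is bought; the pyranone ring is closed first (Wittig olefination and lactonisation of iodosalicylaldehyde 2); the oxirane is formed in step 5 and opened again in step 8.

Key step: step 5

Assumption: the (R)-BINOL antipode is taken to give the 2'S oxirane, by analogy with the sense of induction of this catalyst family on chalcone-type aryl enones; if the β,β-dimethyl enone responds in the opposite sense, (S)-BINOL is used with no other change. Primed locants C1'–C3' count the chain from the carbon bound to coumarin C6.

## Route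

Step 1
Reactants: 1 2-hydroxy-4-methoxybenzaldehyde
Product: 2 2-hydroxy-5-iodo-4-methoxybenzaldehyde
Conditions: ICl (1.05 equiv), AcOH, rt
Reagents that add atoms: iodine monochloride, ClI
Why: Electrophilic aromatic iodination; C5, para to the free phenol and ortho to the methoxy group, is the most activated and least crowded position, C3 between the two oxygens being shielded.

Step 2
Reactants: 2 2-hydroxy-5-iodo-4-methoxybenzaldehyde; 3 ethyl (triphenylphosphoranylidene)acetate
Product: 6 6-iodo-7-methoxycoumarin, via E-hydroxycinnamate ester 4 (not isolated), via Z-hydroxycinnamate ester 5 (not isolated)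
Conditions: PhNEt2, reflux (about 215 °C)
Reagents that add atoms: none
Why: Wittig olefination by the stabilised ylide gives the ortho-hydroxycinnamates, and at the reflux temperature of PhNEt2 the E ester isomerises to the Z ester, whose phenol closes the pyranone ring by lactonisation with loss of ethanol.

Step 3
Reactants: 6 6-iodo-7-methoxycoumarin; 7 2-methylbut-3-yn-2-ol
Product: 8 6-(3-hydroxy-3-methylbut-1-yn-1-yl)-7-methoxycoumarin
Conditions: PdCl2(PPh3)2 (2 mol%), CuI (4 mol%), Et3N, THF, 45 °C
Reagents that add atoms: none
Why: Sonogashira coupling, in which oxidative addition of the aryl iodide to zerovalent palladium, transmetalation from the copper acetylide and reductive elimination form the C6–C(sp) bond, the lactone being inert to the tertiary amine.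

Step 4
Reactants: 8 6-(3-hydroxy-3-methylbut-1-yn-1-yl)-7-methoxycoumarin
Product: 10 7-methoxy-6-(3-methylbut-2-enoyl)coumarin, via allenol 9 (not isolated)
Conditions: p-TsOH·H2O (0.3 equiv), ClCH2CH2Cl, 70 °C
Reagents that add atoms: none
Why: Meyer–Schuster rearrangement, in which acid ionises the tertiary propargylic alcohol, the water lost re-adds at the aryl-bearing alkyne carbon of the propargyl/allenyl cation (stabilised by the ortho-methoxyaryl ring) and the allenol tautomerises to the conjugated enone, a formal 1,3-hydroxyl shift that retains no outside atom; the C7 methyl ether rules out oxa-Michael closure to a chromanone.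

Step 5
Reactants: 10 7-methoxy-6-(3-methylbut-2-enoyl)coumarin
Product: 11 6-[(2S)-3,3-dimethyloxirane-2-carbonyl]-7-methoxycoumarin
Conditions: La(OiPr)3 (10 mol%), (R)-BINOL (10 mol%), Ph3As=O (10 mol%), tBuOOH (1.5 equiv, in decane), 4 Å MS, THF, rt
Reagents that add atoms: tert-butyl hydroperoxide, CC(C)(C)OO
Why: The lanthanum alkoxide–BINOL complex, kept monomeric by Ph3As=O, exchanges an alkoxide for tert-butylperoxide and binds the aryl ketone oxygen of the s-cis enone (the ortho methoxy group can act as a second donor), so that the metal-bound peroxide adds in conjugate fashion to C3' and the resulting lanthanum enolate then attacks the proximal peroxide oxygen through C2' with loss of tert-butoxide. The closest known reaction is the lanthanide–BINOL-catalysed asymmetric Weitz–Scheffer epoxidation of aryl enones, applied here to a β,β-dimethyl member of that class, a substitution pattern for which base-mediated peroxide epoxidation itself is long established. The oxirane closes in a 3-exo-tet mode. C2' is the only new stereocentre: because the peroxide stays bridged to lanthanum from addition through closure, the enone face chosen by the (R)-BINOL pocket is the face on which the C2'–O bond forms, and since C3' carries two methyl groups neither alkene geometry nor C2'–C3' rotation can produce a diastereomer. The step needs enantioface selection, which rests on rigid two-point binding of the substrate in the chiral pocket, and chemoselectivity, which is secured because the lanthanum-activated aryl enone is far more electrophilic than the coumarin C3–C4 alkene, part of an aryl-conjugated lactone that is a poor acceptor for hydroperoxide and a weak donor to the metal.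

Step 6
Reactants: 11 6-[(2S)-3,3-dimethyloxirane-2-carbonyl]-7-methoxycoumarin
Product: 12 6-[(R)-[(2R)-3,3-dimethyloxiran-2-yl](hydroxy)methyl]-7-methoxycoumarin
Conditions: Zn(BH4)2 (Et2O solution, 1.5 equiv), CH2Cl2/Et2O, −20 °C; then aq NH4Cl
Reagents that add atoms: none
Why: Chelation-controlled hydride reduction, in which zinc bridges the ketone and oxirane oxygens in a five-membered chelate and hydride reaches C1' from the face away from C3', setting the 1'R centre (erythro to C2') by 1,2-induction from the oxirane, while lactone and oxirane are inert to this mild borohydride at low temperature.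

Step 7
Reactants: 12 6-[(R)-[(2R)-3,3-dimethyloxiran-2-yl](hydroxy)methyl]-7-methoxycoumarin
Product: 13 6-[(R)-(tert-butyldimethylsilyloxy)[(2R)-3,3-dimethyloxiran-2-yl]methyl]-7-methoxycoumarin
Conditions: TBSCl (1.5 equiv), imidazole (3 equiv), DMAP (cat.), DMF, rt
Reagents that add atoms: tert-butyldimethylsilyl chloride, CC(C)(C)[Si](C)(C)Cl
Why: Silylation of the secondary benzylic alcohol under imidazole catalysis, mild enough to avoid Payne rearrangement or opening of the neighbouring oxirane, with no stereocentre touched.

Step 8
Reactants: 13 6-[(R)-(tert-butyldimethylsilyloxy)[(2R)-3,3-dimethyloxiran-2-yl]methyl]-7-methoxycoumarin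
Product: 14 6-[(1R,2R)-1-(tert-butyldimethylsilyloxy)-2,3-dihydroxy-3-methylbutyl]-7-methoxycoumarin
Conditions: HClO4 (cat., about 0.05 M), THF/H2O 3:1, 0 °C
Reagents that add atoms: water, O
Why: Acid-catalysed epoxide hydrolysis, in which water opens the protonated oxirane at the tertiary C3' (borderline SN1) so that the C2'–O bond is never broken and C2' keeps its configuration, C3' not being stereogenic, while catalytic acid at 0 °C should spare the hindered secondary silyl ether.

Step 9
Reactants: 14 6-[(1R,2R)-1-(tert-butyldimethylsilyloxy)-2,3-dihydroxy-3-methylbutyl]-7-methoxycoumarin; 15 (R)-2-methylbutanoic acid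
Product: 17 (1R,2R)-1-(tert-butyldimethylsilyloxy)-3-hydroxy-1-(7-methoxy-2-oxo-2H-chromen-6-yl)-3-methylbutan-2-yl (2R)-2-methylbutanoate, via mixed anhydride 16 (not isolated)
Conditions: 15, 2,4,6-Cl3C6H2COCl, Et3N, THF, 0 °C to rt; then 14, DMAP, toluene, rt
Reagents that add atoms: none
Why: Yamaguchi esterification, in which DMAP attacks the mixed anhydride at the aliphatic carbonyl and the acylpyridinium acylates the secondary O2'–H, the tertiary O3'–H being too hindered to compete, and the saturated α-branched acyl group should not epimerise under these conditions.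

Step 10
Reactants: 17 (1R,2R)-1-(tert-butyldimethylsilyloxy)-3-hydroxy-1-(7-methoxy-2-oxo-2H-chromen-6-yl)-3-methylbutan-2-yl (2R)-2-methylbutanoate
Product: 18 (1R,2R)-1,3-dihydroxy-1-(7-methoxy-2-oxo-2H-chromen-6-yl)-3-methylbutan-2-yl (2R)-2-methylbutanoate
Conditions: HF·pyridine, pyridine, THF, 0 °C to rt
Reagents that add atoms: none
Why: Fluoride-mediated desilylation under buffered, mildly acidic conditions, which cleaves the Si–O bond without forming a free alkoxide and so should suppress 1,2-acyl migration from O2' to O1' or O3' and leave the lactone intact.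

## Compound list

1 | 2-hydroxy-4-methoxybenzaldehyde | COc1ccc(C=O)c(O)c1 | starting material
2 | 2-hydroxy-5-iodo-4-methoxybenzaldehyde | COc1cc(O)c(C=O)cc1I | intermediate
3 | ethyl (triphenylphosphoranylidene)acetate | CCOC(=O)C=P(c1ccccc1)(c1ccccc1)c1ccccc1 | starting material
4 | ethyl (E)-3-(2-hydroxy-5-iodo-4-methoxyphenyl)prop-2-enoate | CCOC(=O)/C=C/c1cc(I)c(OC)cc1O | intermediate (not isolated)
5 | ethyl (Z)-3-(2-hydroxy-5-iodo-4-methoxyphenyl)prop-2-enoate | CCOC(=O)/C=C\c1cc(I)c(OC)cc1O | intermediate (not isolated)
6 | 6-iodo-7-methoxycoumarin (6-iodo-7-methoxy-2H-chromen-2-one) | COc1cc2oc(=O)ccc2cc1I | intermediate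
7 | 2-methylbut-3-yn-2-ol | CC(C)(O)C#C | starting material
8 | 6-(3-hydroxy-3-methylbut-1-yn-1-yl)-7-methoxycoumarin | COc1cc2oc(=O)ccc2cc1C#CC(C)(C)O | intermediate
9 | 6-(1-hydroxy-3-methylbuta-1,2-dien-1-yl)-7-methoxycoumarin (allenol) | COc1cc2oc(=O)ccc2cc1C(O)=C=C(C)C | intermediate (not isolated)
10 | 7-methoxy-6-(3-methylbut-2-enoyl)coumarin | CC(C)=CC(=O)c1cc2ccc(=O)oc2cc1OC | intermediate
11 | 6-[(2S)-3,3-dimethyloxirane-2-carbonyl]-7-methoxycoumarin | O1[C@H](C(=O)c2cc3ccc(=O)oc3cc2OC)C1(C)C | intermediate
12 | 6-[(R)-[(2R)-3,3-dimethyloxiran-2-yl](hydroxy)methyl]-7-methoxycoumarin | O1[C@H]([C@H](O)c2cc3ccc(=O)oc3cc2OC)C1(C)C | intermediate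
13 | 6-[(R)-(tert-butyldimethylsilyloxy)[(2R)-3,3-dimethyloxiran-2-yl]methyl]-7-methoxycoumarin | O1[C@H]([C@H](O[Si](C)(C)C(C)(C)C)c2cc3ccc(=O)oc3cc2OC)C1(C)C | intermediate
14 | 6-[(1R,2R)-1-(tert-butyldimethylsilyloxy)-2,3-dihydroxy-3-methylbutyl]-7-methoxycoumarin | O[C@H]([C@H](O[Si](C)(C)C(C)(C)C)c1cc2ccc(=O)oc2cc1OC)C(C)(C)O | intermediate
15 | (R)-2-methylbutanoic acid | CC[C@@H](C)C(=O)O | starting material
16 | (2R)-2-methylbutanoic 2,4,6-trichlorobenzoic anhydride | CC[C@@H](C)C(=O)OC(=O)c1c(Cl)cc(Cl)cc1Cl | intermediate (not isolated)
17 | (1R,2R)-1-(tert-butyldimethylsilyloxy)-3-hydroxy-1-(7-methoxy-2-oxo-2H-chromen-6-yl)-3-methylbutan-2-yl (2R)-2-methylbutanoate | CC[C@@H](C)C(=O)O[C@H]([C@H](O[Si](C)(C)C(C)(C)C)c1cc2ccc(=O)oc2cc1OC)C(C)(C)O | intermediate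
18 | (1R,2R)-1,3-dihydroxy-1-(7-methoxy-2-oxo-2H-chromen-6-yl)-3-methylbutan-2-yl (2R)-2-methylbutanoate | CC[C@@H](C)C(=O)O[C@H]([C@H](O)c1cc2ccc(=O)oc2cc1OC)C(C)(C)O | target

## Step count and risks

Total step count: 10. Longest linear sequence: 10 steps (from 1 to 18).

Steps most likely to fail:

1. Step 5. Conjugate addition of the metal-bound peroxide at the doubly substituted C3' may be slow, and enantioface discrimination may be poor because the single β-substituent that normally orients an enone in the pocket is replaced by two methyl groups, one cis to the carbonyl. Fallback, setting out from iodide 6 and returning at 11: the C2' centre is made by allylic alcohol epoxidation instead. 3-Methylbut-2-en-1-ol is epoxidised under Sharpless conditions (Ti(OiPr)4, D-(−)-diethyl tartrate, tBuOOH, 4 Å MS, CH2Cl2, −20 °C; the tartrate antipode that by the usual face rule gives the 2R product) to [(2R)-3,3-dimethyloxiran-2-yl]methanol F1. Parikh–Doering oxidation (SO3·pyridine, DMSO, iPr2NEt) gives (2S)-3,3-dimethyloxirane-2-carbaldehyde F2. Nozaki–Hiyama–Kishi coupling with 6 (CrCl2, NiCl2 cat., DMF, rt) gives 6-[[(2R)-3,3-dimethyloxiran-2-yl](hydroxy)methyl]-7-methoxycoumarin as a mixture of C1' epimers F3, and Dess–Martin oxidation converges both epimers on epoxy ketone 11.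

2. Step 6. Facial selectivity may erode if zinc is held by the ortho-methoxy/carbonyl pair instead of the carbonyl/oxirane pair, and hydride may attack the coumarin lactone if the ketone reduction is slow. Fallback, setting out from 11 and returning at 12: catalyst-controlled Corey–Bakshi–Shibata reduction with (R)-2-methyl-CBS-oxazaborolidine and BH3·SMe2 (or catecholborane) in CH2Cl2 at low temperature. This antipode should deliver hydride to the Si face of C1' if the aryl group acts as the large substituent, and it does not depend on chelation; no new compound is formed.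

3. Step 8. The acid may cleave the silyl ether prematurely, the opening C3' cation may undergo a 1,2-hydride shift from C2' to give a C2' ketone, or the electron-rich benzylic C1' may ionise with loss of configuration. Fallback, setting out from 12 and returning at 14: the order of hydrolysis and protection is reversed. The oxirane of unprotected 12 is hydrolysed (dilute aqueous oxalic acid in THF, or water–dioxane at 60 °C) to 6-[(1R,2R)-1,2,3-trihydroxy-3-methylbutyl]-7-methoxycoumarin F4. The triol is then mono-silylated (TBSCl, imidazole, DMF, −20 °C) at benzylic O1', which should be more accessible than O2' next to the fully substituted C3'.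

## Further compounds

F1 | step 5 | [(2R)-3,3-dimethyloxiran-2-yl]methanol | O1[C@H](CO)C1(C)C
F2 | step 5 | (2S)-3,3-dimethyloxirane-2-carbaldehyde | O1[C@H](C=O)C1(C)C
F3 | step 5 | 6-[[(2R)-3,3-dimethyloxiran-2-yl](hydroxy)methyl]-7-methoxycoumarin, mixture of C1' epimers | O1[C@H](C(O)c2cc3ccc(=O)oc3cc2OC)C1(C)C
F0 | step 6 | none | none
F4 | step 8 | 6-[(1R,2R)-1,2,3-trihydroxy-3-methylbutyl]-7-methoxycoumarin | O[C@H]([C@H](O)c1cc2ccc(=O)oc2cc1OC)C(C)(C)O
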